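In maple, at 20 °C, the charged impurity removes free enzyme 919 times faster than unfolding does, so I keep my books on the catalyst before I look at the substrate. The flasks differ in temperature, and ash changes temperature during its run.

| flask | substrate | precatalyst | impurity | temperature | time | remark |
|---|---|---|---|---|---|---|
| elm | 35 mM | 33 µM | 23 µM | 50 °C | 1.0 h |  |
| maple | 35 mM | 33 µM | 23 µM | 20 °C | 1.0 h |  |
| birch | 35 mM | 33 µM | 23 µM | −10 °C | 1.0 h |  |
| ash | 35 mM | 33 µM | 23 µM |  | 1.0 h | at −10 °C until 12 min, from then on at 50 °C |

    free enzyme → unfolded enzyme (k1 = 9.08 × 10⁻⁴ min⁻¹, Ea1 = 217 kJ mol⁻¹)
    substrate + free enzyme → product + free enzyme, rate k2*[substrate]*[free enzyme]/(1 + ([substrate]/Km2)) (Km2 = 22.3 mM, k2 = 2630 M⁻¹ min⁻¹, Ea2 = 50.0 kJ mol⁻¹)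
    precatalyst → free enzyme (k3 = 0.121 min⁻¹, Ea3 = 76.0 kJ mol⁻¹)
    free enzyme + impurity → spent catalyst (k4 = 36300 M⁻¹ min⁻¹, Ea4 = 43.0 kJ mol⁻¹)
    (constants at 20 °C)

- constants are those at 20 °C; use the activation energies for any other temperature

- the flask that comes out highest in amount of product, in percent of the substrate charged, or "all alike" when all lie within 1.5 percentage points (elm / maple / birch / ash / all alike)
- product at the end, in percent of the substrate charged, elm
- product at the end, in percent of the substrate charged, maple
- product at the end, in percent of the substrate charged, birch
- product at the end, in percent of the substrate charged, ash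

The ledger is for maple. The first entry is the capture. Precatalyst releases free enzyme with constant 0.121 min⁻¹, while the impurity charge removes it at 0.835 min⁻¹, which is faster. I therefore treat capture as immediate while impurity lasts, a rough step, since that rate falls as the impurity falls. The impurity charge of 23 µM is smaller than the precatalyst charge of 33 µM, so impurity is the limiting reagent of this capture. Its whole charge goes into spent catalyst.

The second entry is what stays, 10.0 µM. I call it the working enzyme W, the precatalyst charge minus the impurity charge. The capture has taken its whole charge, by this reckoning, once the precatalyst has fallen to W. That takes 9.87 min, and I let W work at full strength for the remaining 50.1 min. This is a rough estimate, since at that moment W still sits in the precatalyst by this same reckoning.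

The third entry is unfolding. The half-life of free enzyme is 12.7 h, longer than the hour, so I book about 0.530 µM there and close the books on the catalyst.

Now the substrate. With W fixed, the reaction is pseudo-first-order at any moment, with a constant that grows as substrate falls. At the charged substrate this constant is 0.0102 min⁻¹, which gives 40.1% conversion. I repeat the step with the substrate at its value halfway through that conversion, and I commit to 44.3% for maple.

I carry no number to elm, birch or ash. From birch to elm, unfolding speeds up 9.9 × 10⁷ times and release 630 times, so the first entry of my ledger is not safe in elm.

The forecast gives 3.6% for elm, 42.6% for maple, 0.5% for birch and 3.6% for ash, and it names maple, because the enzyme left “keeps working for most of the hour, which makes maple clearly highest”.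

Maple gives 43.2% against my 44.3%, and it stands highest, with elm at 3.60%, birch at 0.513% and ash at 3.62%. At 1.00 h maple holds 69.7% of its catalyst as spent catalyst, 28.9% as free enzyme, 1.30% as unfolded enzyme and 0.0703% as precatalyst, while W is 30.3% of the charge. A neighbour of maple charged with 13.0 µM of precatalyst has W at −10.0 µM, so by the ledger impurity is left over by 43.5% of its charge. That neighbour keeps 44% of its impurity and ends with 2.33% product.

Its constants were chosen freely, and the outcome is calculated.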